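**Retrosynthetic overview**
1. Structural handle: C1' of the cyclopentane is a quaternary stereocentre carrying CH3, the CMe2 carbon C2' and the carbinol carbon C1 of the cyclohexane. This is the pattern a 1-methylcyclohexene oxide leaves when its ring CH2 shifts to the methyl-bearing carbon (six-ring to five-ring) and the former epoxide CH becomes C1 as CHO.
2. Target 18 ⇐ chloride opening of the 7-oxabicyclo[2.2.1]heptane bromoether 17 (sets C4–Cl) ⇐ bromoetherification of cyclohexenol 16 (sets C3–Br) ⇐ RCM of diene 15 ⇐ asymmetric allylation of ketone 14 (sets C1).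
3. 14 ⇐ bromo aldehyde 10 + 3-methylbut-3-enyl Grignard; the C3'–Br of 10 ⇐ the C3' ketone of keto aldehyde 6 (CHO masked as acetal, CBS reduction, Appel inversion).
4. 6 ⇐ Lewis-acid semipinacol ring contraction of epoxy ketone 5 ⇐ Shi epoxidation of 2,2,3-trimethylcyclohex-3-enone 4 ⇐ 3-methylcyclohex-2-enone + two equivalents of MeI.
5. Ring order: cyclopentane (step 3, by contraction of the starting six-ring), cyclohexene (step 11, RCM), transient oxa-bridge (step 12, opened in step 13).

Key step: step 3

Locants: C1–C6 for the cyclohexane (C1 carbinol, C3 CHBr, C4 CClMe); C1'–C5' for the cyclopentane (C1' quaternary CMe, C2' CMe2, C3' CHBr).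
The enantiomer of the allylborane in step 10 is chosen to add allyl to the Re face of ketone 14 and so deliver (4R)-15; a test on a model ketone RL–CO–RS (Re-face addition: acetophenone → (R)-2-phenylpent-4-en-2-ol) serves as a check on the sense. The reagent is not commercial; it would be prepared from commercial B-methoxy-9-BBN by the known insertion, resolution and allylation sequence, which is not counted in the step total.

**Step 1**
Reactants: 1 3-methylcyclohex-2-en-1-one; 2 iodomethane
Product: 4 2,2,3-trimethylcyclohex-3-en-1-one, via 2,3-dimethylcyclohex-3-en-1-one 3 (not isolated)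
Conditions: t-BuOK (2.3 equiv), t-BuOH–THF, 0 °C; MeI (2.6 equiv), 0 °C → rt
Reagents that add atoms: iodomethane (second equivalent), CI
Why: Deconjugative α,α-dialkylation of an enone through its thermodynamic dienolate (the reaction type of the 4,4-dimethylation of steroidal Δ4-3-ketones): the first MeI alkylates C2 to give the β,γ-enone 3, whose doubly activated C2–H is removed again by the excess base so that the second MeI enters at the same carbon; the alkene ends out of conjugation because C2 becomes quaternary, and no stereocentre remains.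

**Step 2**
Reactants: 4 2,2,3-trimethylcyclohex-3-en-1-one
Product: 5 (1S,6R)-1,2,2-trimethyl-7-oxabicyclo[4.1.0]heptan-3-one
Conditions: D-fructose-derived Shi ketone (30 mol %), Oxone, K2CO3, Bu4NHSO4, MeCN–DMM / aq. Na2B4O7–EDTA buffer (pH 10.5), 0 °C
Reagents that add atoms: Oxone (potassium peroxymonosulfate), [K+].[O-]S(=O)(=O)OO
Why: Shi asymmetric epoxidation of a trisubstituted alkene by the chiral dioxirane (spiro transition state); by analogy with 1-substituted cyclohexenes the D-fructose-derived ketone should give the (1S,6R)-epoxide and so set both epoxide carbons, while the quaternary C2 rules out conjugation or β-elimination of the β,γ-epoxy ketone in the basic buffer.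

**Step 3**
Reactants: 5 (1S,6R)-1,2,2-trimethyl-7-oxabicyclo[4.1.0]heptan-3-one
Product: 6 (R)-1,2,2-trimethyl-3-oxocyclopentane-1-carbaldehyde
Conditions: MABR [MeAl(OAr)2, Ar = 4-bromo-2,6-di-tert-butylphenyl; 2.0 equiv, from Me3Al + 2 ArOH, CH2Cl2, rt]; then 5, CH2Cl2, −78 → −20 °C
Reagents that add atoms: none
Why: The bulky oxophilic aluminium Lewis acid binds the epoxide oxygen and the C–O bond at the methyl-bearing carbon lengthens toward a tertiary cation while the oxygen stays on the CH carbon and pushes; the ring CH2 (C5 of the cyclohexanone) then shifts from the CH carbon to the electron-poor carbon and the CH carbon collapses to the aldehyde. This is a Meinwald/semipinacol rearrangement, closest to the MABR-mediated conversion of 1-methylcyclohexene oxide into 1-methylcyclopentanecarbaldehyde. The cyclopentane is closed by this 1,2-alkyl shift, a ring contraction in which the new C1'–C5' bond forms inside the old six-membered ring. The only new stereocentre, C1', is controlled by the epoxide configuration, because the migrating carbon enters on the face opposite the departing oxygen (inversion at the terminus), so (1S,6R)-5 should give (R)-6. The step needs ring-bond migration to win over hydride migration (which would give 2,2,3-trimethylcyclohexane-1,4-dione); the very hindered aluminium reagent favours the path that ends in an aldehyde complex with Al syn to H over a ketone complex flanked by two substituted carbons. Methyl migration from the neighbouring CMe2 is disfavoured because it would place a cation α to the C=O, and the inductive pull of that ketone keeps the opening concerted enough to transfer the configuration.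

**Step 4**
Reactants: 6 (R)-1,2,2-trimethyl-3-oxocyclopentane-1-carbaldehyde
Product: 7 (3R)-3-(dimethoxymethyl)-2,2,3-trimethylcyclopentan-1-one
Conditions: HC(OMe)3, MeOH, PPTS (cat.), rt
Reagents that add atoms: trimethyl orthoformate, COC(OC)OC
Why: Acid-catalysed acetalisation is chemoselective for the aldehyde because the ketone is flanked by a quaternary carbon; it masks the CHO for the reduction and bromination at C3' and touches no stereocentre.

**Step 5**
Reactants: 7 (3R)-3-(dimethoxymethyl)-2,2,3-trimethylcyclopentan-1-one
Product: 8 (1R,3R)-3-(dimethoxymethyl)-2,2,3-trimethylcyclopentan-1-ol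
Conditions: (S)-Me-CBS (20 mol %), BH3·SMe2, THF, −20 °C; MeOH
Reagents that add atoms: none
Why: Corey–Bakshi–Shibata reduction under reagent control: the ketone has a fully substituted α-carbon on one side and CH2 on the other, so the (S)-catalyst should give the (R)-carbinol (OH trans to the dimethoxymethyl group), overriding the modest bias of the ring, which is expected to be mismatched.

**Step 6**
Reactants: 8 (1R,3R)-3-(dimethoxymethyl)-2,2,3-trimethylcyclopentan-1-ol
Product: 9 (1S,3R)-1-bromo-3-(dimethoxymethyl)-2,2,3-trimethylcyclopentane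
Conditions: PPh3, CBr4, 2,6-lutidine, toluene, 0 → 60 °C
Reagents that add atoms: carbon tetrabromide, BrC(Br)(Br)Br
Why: Appel reaction: bromide displaces the alkoxyphosphonium group in an SN2 step with inversion, which should give the (S)-bromide cis to the dimethoxymethyl group; the non-ionising conditions and the lutidine buffer are chosen to avoid methyl shift from the neighbouring CMe2 and acetal cleavage.

**Step 7**
Reactants: 9 (1S,3R)-1-bromo-3-(dimethoxymethyl)-2,2,3-trimethylcyclopentane
Product: 10 (1R,3S)-3-bromo-1,2,2-trimethylcyclopentane-1-carbaldehyde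
Conditions: TFA–H2O, CH2Cl2, 0 °C → rt
Reagents that add atoms: water, O
Why: Acid hydrolysis of the dimethyl acetal; the neopentyl-type secondary bromide is inert to aqueous acid and the aldehyde has no α-hydrogen, so no stereocentre is at risk.

**Step 8**
Reactants: 10 (1R,3S)-3-bromo-1,2,2-trimethylcyclopentane-1-carbaldehyde; 11 4-bromo-2-methylbut-1-ene
Product: 13 1-[(1R,3S)-3-bromo-1,2,2-trimethylcyclopentyl]-4-methylpent-4-en-1-ol (both carbinol epimers), via (3-methylbut-3-en-1-yl)magnesium bromide 12 (not isolated)
Conditions: 11, Mg, THF, rt; then 10, THF, −78 → 0 °C; aq. NH4Cl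
Reagents that add atoms: none
Why: Grignard addition to the aldehyde; the hindered secondary alkyl bromide does not couple with the Grignard reagent at low temperature, and the new carbinol centre is left uncontrolled because it is oxidised in the next step.

**Step 9**
Reactants: 13 1-[(1R,3S)-3-bromo-1,2,2-trimethylcyclopentyl]-4-methylpent-4-en-1-ol
Product: 14 1-[(1R,3S)-3-bromo-1,2,2-trimethylcyclopentyl]-4-methylpent-4-en-1-one
Conditions: Dess–Martin periodinane, NaHCO3, CH2Cl2, rt
Reagents that add atoms: none
Why: Dess–Martin oxidation of a hindered secondary alcohol to the ketone under neutral conditions that leave the bromide and the 1,1-disubstituted alkene alone; both epimers converge.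

**Step 10**
Reactants: 14 1-[(1R,3S)-3-bromo-1,2,2-trimethylcyclopentyl]-4-methylpent-4-en-1-one
Product: 15 (4R)-4-[(1R,3S)-3-bromo-1,2,2-trimethylcyclopentyl]-7-methylocta-1,7-dien-4-ol
Conditions: B-allyl-10-phenyl-9-borabicyclo[3.3.2]decane (1.5 equiv, whichever enantiomer leads to the 4R alcohol), Et2O, −78 °C → rt; aq. NaOH work-up
Reagents that add atoms: B-allyl-10-phenyl-9-borabicyclo[3.3.2]decane (drawn without its configuration), C=CCB1C(c2ccccc2)C2CCCC1CCC2
Why: Asymmetric allylboration of a ketone through a chair Zimmerman–Traxler transition state with the tert-alkyl group equatorial and the CH2 chain in the pocket beside the 10-phenyl group; reagent control should place allyl on the Re face and set C1 as (R), since the adjacent quaternary C1' (CH3 versus ring CH2) gives little bias of its own.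

**Step 11**
Reactants: 15 (4R)-4-[(1R,3S)-3-bromo-1,2,2-trimethylcyclopentyl]-7-methylocta-1,7-dien-4-ol
Product: 16 (1R)-1-[(1R,3S)-3-bromo-1,2,2-trimethylcyclopentyl]-4-methylcyclohex-3-en-1-ol
Conditions: Grubbs II (5 mol %), CH2Cl2 (0.01 M), 40 °C
Reagents that add atoms: none
Why: Ring-closing metathesis of a monosubstituted with a 1,1-disubstituted alkene closes the cyclohexene with its trisubstituted C3=C4 bond (methyl on C4) and loses ethylene; the free tertiary alcohol is tolerated and no stereocentre is touched.

**Step 12**
Reactants: 16 (1R)-1-[(1R,3S)-3-bromo-1,2,2-trimethylcyclopentyl]-4-methylcyclohex-3-en-1-ol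
Product: 17 (1S,2S,4R)-2-bromo-4-[(1R,3S)-3-bromo-1,2,2-trimethylcyclopentyl]-1-methyl-7-oxabicyclo[2.2.1]heptane (2-endo-bromo)
Conditions: NBS, CH2Cl2, 0 °C, dark
Reagents that add atoms: N-bromosuccinimide, O=C1CCC(=O)N1Br
Why: Transannular bromoetherification as known for cyclohex-3-en-1-ols: bromonium formation is reversible and only the ion on the face opposite the C1 hydroxyl can be captured by that hydroxyl at the methyl-bearing carbon (Markovnikov, anti addition), so bromine ends anti to oxygen and C3 is set as (S).

**Step 13**
Reactants: 17 (1S,2S,4R)-2-bromo-4-[(1R,3S)-3-bromo-1,2,2-trimethylcyclopentyl]-1-methyl-7-oxabicyclo[2.2.1]heptane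
Product: 18 (1R,3S,4S)-3-bromo-1-[(1R,3S)-3-bromo-1,2,2-trimethylcyclopentyl]-4-chloro-4-methylcyclohexan-1-ol (target)
Conditions: BCl3 (1.05 equiv), CH2Cl2, −78 °C; cold aq. NaHCO3
Reagents that add atoms: boron trichloride, ClB(Cl)Cl
Why: Boron trihalide cleavage of a bridging tertiary ether: the endo C–Br bond is antiperiplanar to the C4–O bond and should assist its ionisation to the bromonium ion, to which the alkoxytrichloroborate held at C1 returns chloride at the methyl-bearing carbon on the face the oxygen left, so C4 is set with net retention (Cl trans to Br, cis to OH) and hydrolysis frees the C1 hydroxyl.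

**Compound list**
1 | 3-methylcyclohex-2-en-1-one | CC1=CC(=O)CCC1 | starting material
2 | iodomethane | CI | starting material
3 | 2,3-dimethylcyclohex-3-en-1-one (racemic, formed and methylated again in the flask) | CC1=CCCC(=O)C1C | intermediate
4 | 2,2,3-trimethylcyclohex-3-en-1-one | CC1=CCCC(=O)C1(C)C | intermediate
5 | (1S,6R)-1,2,2-trimethyl-7-oxabicyclo[4.1.0]heptan-3-one | CC1(C)C(=O)CC[C@H]2O[C@@]12C | intermediate
6 | (R)-1,2,2-trimethyl-3-oxocyclopentane-1-carbaldehyde | CC1(C)C(=O)CC[C@@]1(C)C=O | intermediate
7 | (3R)-3-(dimethoxymethyl)-2,2,3-trimethylcyclopentan-1-one | CC1(C)C(=O)CC[C@@]1(C)C(OC)OC | intermediate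
8 | (1R,3R)-3-(dimethoxymethyl)-2,2,3-trimethylcyclopentan-1-ol | CC1(C)[C@H](O)CC[C@@]1(C)C(OC)OC | intermediate
9 | (1S,3R)-1-bromo-3-(dimethoxymethyl)-2,2,3-trimethylcyclopentane | CC1(C)[C@@H](Br)CC[C@@]1(C)C(OC)OC | intermediate
10 | (1R,3S)-3-bromo-1,2,2-trimethylcyclopentane-1-carbaldehyde | CC1(C)[C@@H](Br)CC[C@@]1(C)C=O | intermediate
11 | 4-bromo-2-methylbut-1-ene | C=C(C)CCBr | starting material
12 | (3-methylbut-3-en-1-yl)magnesium bromide | C=C(C)CC[Mg]Br | intermediate
13 | 1-[(1R,3S)-3-bromo-1,2,2-trimethylcyclopentyl]-4-methylpent-4-en-1-ol (carbinol epimers) | CC1(C)[C@@H](Br)CC[C@@]1(C)C(O)CCC(C)=C | intermediate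
14 | 1-[(1R,3S)-3-bromo-1,2,2-trimethylcyclopentyl]-4-methylpent-4-en-1-one | CC1(C)[C@@H](Br)CC[C@@]1(C)C(=O)CCC(C)=C | intermediate
15 | (4R)-4-[(1R,3S)-3-bromo-1,2,2-trimethylcyclopentyl]-7-methylocta-1,7-dien-4-ol | CC1(C)[C@@H](Br)CC[C@@]1(C)[C@](O)(CC=C)CCC(C)=C | intermediate
16 | (1R)-1-[(1R,3S)-3-bromo-1,2,2-trimethylcyclopentyl]-4-methylcyclohex-3-en-1-ol | CC1(C)[C@@H](Br)CC[C@@]1(C)[C@@]1(O)CCC(C)=CC1 | intermediate
17 | (1S,2S,4R)-2-bromo-4-[(1R,3S)-3-bromo-1,2,2-trimethylcyclopentyl]-1-methyl-7-oxabicyclo[2.2.1]heptane | CC1(C)[C@@H](Br)CC[C@@]1(C)[C@@]12CC[C@](C)(O2)[C@@H](Br)C1 | intermediate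
18 | (1R,3S,4S)-3-bromo-1-[(1R,3S)-3-bromo-1,2,2-trimethylcyclopentyl]-4-chloro-4-methylcyclohexan-1-ol | CC1(C)[C@@H](Br)CC[C@@]1(C)[C@@]1(O)CC[C@](C)(Cl)[C@@H](Br)C1 | target

**Totals**
Total step count: 13. Longest linear sequence: 13 steps (1 → 18).

**Steps most likely to fail**

Step 3. Hydride migration from the epoxide CH carbon may compete with ring-bond migration, and stereochemical fidelity may erode if the tertiary cation becomes free before the shift. The fallback sets out from 4 and comes back at 6. Alkene 4 is epoxidised with the enantiomeric (L-fructose-derived) Shi ketone to (1R,6S)-1,2,2-trimethyl-7-oxabicyclo[4.1.0]heptan-3-one F1. Aqueous HBr in CHCl3 at 0 °C opens it at the tertiary carbon with inversion to (3S,4S)-3-bromo-4-hydroxy-2,2,3-trimethylcyclohexan-1-one F2. Silver-assisted halohydrin semipinacol rearrangement (AgBF4, 2,6-di-tert-butylpyridine, CH2Cl2, −40 °C) then takes place from the diequatorial conformer, in which the ring bond C4–C5, not the C4–H bond, is antiperiplanar to C–Br. That bond migrates with a second inversion, so the two inversions should deliver (R)-6, and ring contraction is enforced stereoelectronically.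

Step 6. Elimination to the cyclopentene, or ionisation with methyl shift from C2', may overtake the backside displacement, because bromide has to approach a neopentyl-type carbon on the face that carries the dimethoxymethyl group. The fallback sets out from 7 and comes back at 9. Ketone 7 is condensed with 1,2-bis(tert-butyldimethylsilyl)hydrazine (cat. Sc(OTf)3) to (3R)-3-(dimethoxymethyl)-2,2,3-trimethylcyclopentan-1-one N-(tert-butyldimethylsilyl)hydrazone F3. CuBr2/Et3N in MeOH converts this to (3R)-1,1-dibromo-3-(dimethoxymethyl)-2,2,3-trimethylcyclopentane F4. One C–Br bond is then reduced with Bu3SnH (1 equiv, Et3B/air, toluene, −78 °C). The α-bromo radical should take hydrogen on the less hindered face, anti to the dimethoxymethyl group, leaving bromine cis to it as in 9, so the sterics that oppose the SN2 step work in favour here.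

Step 13. The ether may ionise at the other bridgehead (C1–O, an ordinary tertiary centre next to the quaternary C1', not slowed by a β-bromine) faster than the bromine-assisted cleavage at C4–O, leading to elimination or skeletal shifts of the cyclopentyl group; chloride may also enter at C3. The fallback sets out from 16 and comes back at 18. The tertiary alcohol is silylated (TESOTf, 2,6-lutidine, CH2Cl2) to triethyl{[(1R)-1-[(1R,3S)-3-bromo-1,2,2-trimethylcyclopentyl]-4-methylcyclohex-3-en-1-yl]oxy}silane F5. Its axial silyloxy group screens the syn face of the ring alkene, so intermolecular bromochlorination with Bu4N+ BrCl2− (CH2Cl2, −78 °C) should form the bromonium ion on the anti face. Chloride then enters anti at the methyl-bearing carbon, giving the triethylsilyl ether of 18, {[(1R,3S,4S)-3-bromo-1-[(1R,3S)-3-bromo-1,2,2-trimethylcyclopentyl]-4-chloro-4-methylcyclohexyl]oxy}triethylsilane F6. HF·pyridine in THF removes the silyl group to give 18, and the trans-dihalide diastereomers are separated by chromatography.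

**Further compounds**
F1 | step 3 | (1R,6S)-1,2,2-trimethyl-7-oxabicyclo[4.1.0]heptan-3-one | CC1(C)C(=O)CC[C@@H]2O[C@]12C
F2 | step 3 | (3S,4S)-3-bromo-4-hydroxy-2,2,3-trimethylcyclohexan-1-one | CC1(C)C(=O)CC[C@H](O)[C@@]1(C)Br
F3 | step 6 | (3R)-3-(dimethoxymethyl)-2,2,3-trimethylcyclopentan-1-one N-(tert-butyldimethylsilyl)hydrazone | CC1(C)C(=NN[Si](C)(C)C(C)(C)C)CC[C@@]1(C)C(OC)OC
F4 | step 6 | (3R)-1,1-dibromo-3-(dimethoxymethyl)-2,2,3-trimethylcyclopentane | CC1(C)C(Br)(Br)CC[C@@]1(C)C(OC)OC
F5 | step 13 | triethyl{[(1R)-1-[(1R,3S)-3-bromo-1,2,2-trimethylcyclopentyl]-4-methylcyclohex-3-en-1-yl]oxy}silane | CC1(C)[C@@H](Br)CC[C@@]1(C)[C@@]1(O[Si](CC)(CC)CC)CCC(C)=CC1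
F6 | step 13 | {[(1R,3S,4S)-3-bromo-1-[(1R,3S)-3-bromo-1,2,2-trimethylcyclopentyl]-4-chloro-4-methylcyclohexyl]oxy}triethylsilane | CC1(C)[C@@H](Br)CC[C@@]1(C)[C@@]1(O[Si](CC)(CC)CC)CC[C@](C)(Cl)[C@@H](Br)C1
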